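**Retrosynthetic overview**
1. Last disconnection: the C3–O ester bond, giving 4'-O-methylepigallocatechin (phenols silylated) and O-silylated ferulic acid.
2. Ring C (closed last): the O1–C2 bond, made by Mitsunobu displacement at the C2 carbinol by a ring A phenol with inversion, from an open chain with anti C2/C3 oxygens.
3. Ring A (closed second, key): the strategy rests on ring A being a phloroglucinol, with oxygen on C5, C7 and C8a (mutually meta) and its only carbon substituent on C4a between two of them. A 3-alkoxyvinylketene and a siloxyalkyne assemble exactly this pattern: 3-(benzyloxy)cyclobutenone supplies C6–C7–C8–C8a, the siloxyalkyne supplies C5 and C4a with the C4–C3–C2 chain and ring B attached.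
4. Siloxyalkyne: ring B aldehyde, vinyl addition, Sharpless kinetic-resolution epoxidation (sets C2 and C3), acetylide opening of the epoxide (adds C4), acetylide oxygenation and O-silylation.
5. Order of rings: B (from the gallate ester), then A (step 12), then C (step 14).

Key step: step 12

Remark: flavan numbering is used for chain and ring A atoms throughout; the two oxygens ortho to the side chain become equivalent after step 13, so the labels C5 and C8a before ring closure are nominal.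

**Route**

Step 1
Reactants: 1 methyl 3,5-dihydroxy-4-methoxybenzoate
Product: 2 methyl 3,5-bis(benzyloxy)-4-methoxybenzoate
Conditions: BnBr (2.4 equiv), K2CO3, DMF, 60 °C
Reagents that add atoms: benzyl bromide BrCc1ccccc1
Why: Williamson etherification of the two phenols, the only acidic sites, should proceed cleanly because the methyl ester and the flanked 4-methoxy group are inert to K2CO3.

Step 2
Reactants: 2 methyl 3,5-bis(benzyloxy)-4-methoxybenzoate
Product: 3 [3,5-bis(benzyloxy)-4-methoxyphenyl]methanol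
Conditions: LiAlH4, THF, 0 °C
Reagents that add atoms: none
Why: Hydride reduction of the methyl ester to the primary benzylic alcohol is routine and leaves the aryl ethers untouched.

Step 3
Reactants: 3 [3,5-bis(benzyloxy)-4-methoxyphenyl]methanol
Product: 4 3,5-bis(benzyloxy)-4-methoxybenzaldehyde
Conditions: activated MnO2, CH2Cl2, rt
Reagents that add atoms: none
Why: Activated MnO2 oxidises benzylic alcohols selectively to the aldehyde without over-oxidation, and the ethers are inert.

Step 4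
Reactants: 4 3,5-bis(benzyloxy)-4-methoxybenzaldehyde
Product: 5 racemic 1-[3,5-bis(benzyloxy)-4-methoxyphenyl]prop-2-en-1-ol
Conditions: CH2=CHMgBr, THF, −78 to 0 °C
Reagents that add atoms: vinylmagnesium bromide C=C[Mg]Br
Why: Grignard 1,2-addition to the aromatic aldehyde gives the secondary allylic alcohol as a racemate, which is the substrate the kinetic resolution needs.

Step 5
Reactants: 5 racemic 1-[3,5-bis(benzyloxy)-4-methoxyphenyl]prop-2-en-1-ol
Product: 6 (S)-[3,5-bis(benzyloxy)-4-methoxyphenyl][(2R)-oxiran-2-yl]methanol (erythro)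
Conditions: Ti(OiPr)4 (0.2 equiv), L-(+)-diisopropyl tartrate (0.25 equiv), t-BuOOH (0.55 equiv), 4 Å MS, CH2Cl2, −20 °C
Reagents that add atoms: tert-butyl hydroperoxide CC(C)(C)OO
Why: Sharpless asymmetric epoxidation under kinetic-resolution conditions, in which the L-(+)-tartrate fixes the alkene face and the (R)-enantiomer of 5 (carbinol hydrogen, not aryl, toward the oxidant) reacts fast, should give the erythro (anti) epoxy alcohol with the S carbinol centre (later C2) and the R oxirane centre (later C3), while the (S)-enantiomer of 5 stays behind and is separated.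

Step 6
Reactants: 6 (S)-[3,5-bis(benzyloxy)-4-methoxyphenyl][(2R)-oxiran-2-yl]methanol
Product: 7 tert-butyl{(S)-[3,5-bis(benzyloxy)-4-methoxyphenyl][(2R)-oxiran-2-yl]methoxy}dimethylsilane
Conditions: TBSCl, imidazole, DMF, rt
Reagents that add atoms: tert-butyldimethylsilyl chloride CC(C)(C)[Si](C)(C)Cl
Why: Silylation of the secondary alcohol under mild amine base leaves the epoxide intact and installs a group that fluoride will later remove together with the aryl silyl ether.

Step 7
Reactants: 7 tert-butyl{(S)-[3,5-bis(benzyloxy)-4-methoxyphenyl][(2R)-oxiran-2-yl]methoxy}dimethylsilane; 8 ethynyltrimethylsilane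
Product: 10 (1S,2R)-1-[3,5-bis(benzyloxy)-4-methoxyphenyl]-1-(tert-butyldimethylsilyloxy)-5-(trimethylsilyl)pent-4-yn-2-ol, via lithium (trimethylsilyl)acetylide 9 (not isolated)
Conditions: 8, n-BuLi, THF, −78 °C; then BF3·OEt2, then 7, −78 °C
Reagents that add atoms: none
Why: BF3-promoted opening of the terminal epoxide by the lithium acetylide (Yamaguchi alkynylation) occurs at the unhindered CH2 terminus at −78 °C, so the C3 centre is not touched and the BF3-bound alkoxide should not trigger 1,2-silyl migration.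

Step 8
Reactants: 10 (1S,2R)-1-[3,5-bis(benzyloxy)-4-methoxyphenyl]-1-(tert-butyldimethylsilyloxy)-5-(trimethylsilyl)pent-4-yn-2-ol
Product: 11 (4R,5S)-4-(benzyloxy)-5-[3,5-bis(benzyloxy)-4-methoxyphenyl]-5-(tert-butyldimethylsilyloxy)-1-(trimethylsilyl)pent-1-yne
Conditions: 2-benzyloxy-1-methylpyridinium triflate (2 equiv), MgO (2 equiv), PhCF3, 85 °C
Reagents that add atoms: 2-benzyloxy-1-methylpyridinium triflate C[n+]1ccccc1OCc1ccccc1.[O-]S(=O)(=O)C(F)(F)F
Why: Benzyl transfer from the 2-benzyloxypyridinium salt under neutral conditions with MgO as acid scavenger should etherify the hindered secondary alcohol without the 1,2-migration of the neighbouring TBS group or the loss of the alkynylsilane that an alkoxide benzylation would risk.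

Step 9
Reactants: 11 (4R,5S)-4-(benzyloxy)-5-[3,5-bis(benzyloxy)-4-methoxyphenyl]-5-(tert-butyldimethylsilyloxy)-1-(trimethylsilyl)pent-1-yne
Product: 12 (4R,5S)-4-(benzyloxy)-5-[3,5-bis(benzyloxy)-4-methoxyphenyl]-5-(tert-butyldimethylsilyloxy)pent-1-yne
Conditions: K2CO3 (cat.), MeOH/THF, rt
Reagents that add atoms: none
Why: Carbonate-catalysed methanolysis (protodesilylation) is selective for the C(sp)–SiMe3 bond and leaves the alkyl TBS ether and the benzyl ethers in place.

Step 10
Reactants: 12 (4R,5S)-4-(benzyloxy)-5-[3,5-bis(benzyloxy)-4-methoxyphenyl]-5-(tert-butyldimethylsilyloxy)pent-1-yne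
Product: 15 (4R,5S)-4-(benzyloxy)-5-[3,5-bis(benzyloxy)-4-methoxyphenyl]-5-(tert-butyldimethylsilyloxy)-1-(triisopropylsilyloxy)pent-1-yne, via lithium acetylide 13 (not isolated), via lithium ynolate 14 (not isolated)
Conditions: n-BuLi (1.0 equiv), THF, −78 °C; LiOOt-Bu (from t-BuOOH and LiN(SiMe3)2, THF, −78 °C), −78 to 0 °C; TIPSOTf, −78 to 0 °C
Reagents that add atoms: lithium tert-butyl peroxide [Li+].CC(C)(C)O[O-]; triisopropylsilyl triflate CC(C)[Si](OS(=O)(=O)C(F)(F)F)(C(C)C)C(C)C
Why: Electrophilic oxygenation of the lithium acetylide by LiOOt-Bu gives the lithium ynolate, which the bulky silyl triflate should capture on oxygen rather than carbon to give the siloxyalkyne, with no stereocentre involved.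

Step 11
Reactants: 16 3-ethoxycyclobut-2-en-1-one
Product: 17 3-(benzyloxy)cyclobut-2-en-1-one
Conditions: BnOH (3 equiv), TsOH·H2O (5 mol %), toluene, 40 °C, reduced pressure (EtOH removed)
Reagents that add atoms: benzyl alcohol OCc1ccccc1
Why: Acid-catalysed transetherification of the vinylogous ester by addition–elimination at C3, the site at which water attacks in the hydrolysis of this enol ether to cyclobutane-1,3-dione, should exchange ethoxy for benzyloxy once the ethanol is removed.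

Step 12
Reactants: 15 (4R,5S)-4-(benzyloxy)-5-[3,5-bis(benzyloxy)-4-methoxyphenyl]-5-(tert-butyldimethylsilyloxy)-1-(triisopropylsilyloxy)pent-1-yne; 17 3-(benzyloxy)cyclobut-2-en-1-one
Product: 22 5-(benzyloxy)-2-{(2R,3S)-2-(benzyloxy)-3-[3,5-bis(benzyloxy)-4-methoxyphenyl]-3-(tert-butyldimethylsilyloxy)propyl}-3-(triisopropylsilyloxy)phenol, via vinylketene 18 (not isolated), via cyclobutenone adduct 19 (not isolated), via dienylketene 20 (not isolated), via cyclohexadienone 21 (not isolated)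
Conditions: 17 (1.5 equiv, free of BnOH), toluene, 80 to 110 °C, sealed tube, Ar
Reagents that add atoms: none
Why: Thermal 4π-electrocyclic opening of 17 should give the 3-benzyloxyvinylketene 18, whose ketene carbon is attacked by the nucleophilic, chain-bearing carbon of the polarised siloxyalkyne 15 in a [2+2] cycloaddition that forms C4a–C8a and C5–C6 and gives the 4-vinylcyclobutenone 19. A second 4π opening leads to the dienylketene 20, ring A closes by 6π-electrocyclisation (C8–C8a) to the cyclohexadienone 21, and tautomerisation gives the phenol 22. The closest known reaction is the Danheiser benzannulation of 3-substituted cyclobutenones with triisopropylsiloxyalkynes to resorcinol monosilyl ethers, run here with a vinylogous ester as the cyclobutenone so that the third oxygen arrives on C7. Ring A is therefore closed by a pericyclic cascade from two open-chain partners and no stereocentre is formed; the C2 and C3 carbinol centres sit away from the reacting alkyne and see only neutral, thermal conditions. The one selectivity needed is the orientation of the [2+2] step, which the oxygen-induced polarisation of the ynol ether secures, so that C4a comes to lie between two oxygen-bearing carbons and the benzyloxy group para to it. The substrate carries no free OH or NH that could trap the ketenes.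

Step 13
Reactants: 22 5-(benzyloxy)-2-{(2R,3S)-2-(benzyloxy)-3-[3,5-bis(benzyloxy)-4-methoxyphenyl]-3-(tert-butyldimethylsilyloxy)propyl}-3-(triisopropylsilyloxy)phenol
Product: 23 5-(benzyloxy)-2-{(2R,3S)-2-(benzyloxy)-3-[3,5-bis(benzyloxy)-4-methoxyphenyl]-3-hydroxypropyl}benzene-1,3-diol
Conditions: TBAF (3 equiv), THF, 0 °C to rt, Ar
Reagents that add atoms: none
Why: Fluoride desilylation cleaves the aryl TIPS ether and the secondary TBS ether in one operation while the benzyl ethers are inert, exposing the two equivalent ortho phenols and the C2 carbinol.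

Step 14
Reactants: 23 5-(benzyloxy)-2-{(2R,3S)-2-(benzyloxy)-3-[3,5-bis(benzyloxy)-4-methoxyphenyl]-3-hydroxypropyl}benzene-1,3-diol
Product: 24 (2R,3R)-3,7-bis(benzyloxy)-2-[3,5-bis(benzyloxy)-4-methoxyphenyl]chroman-5-ol (2,3-cis)
Conditions: PPh3, DIAD, THF, 0 °C
Reagents that add atoms: none
Why: In this intramolecular Mitsunobu etherification the only alcohol, the C2 carbinol, is activated as its oxyphosphonium ion and displaced by an ortho phenoxide in a 6-exo-tet SN2 closure with inversion, which turns the (2S,3R) anti chain into the (2R,3R) 2,3-cis flavan, the C3 oxygen being blocked as its benzyl ether so that no epoxide can form.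

Step 15
Reactants: 24 (2R,3R)-3,7-bis(benzyloxy)-2-[3,5-bis(benzyloxy)-4-methoxyphenyl]chroman-5-ol
Product: 25 4'-O-methylepigallocatechin [(2R,3R)-2-(3,5-dihydroxy-4-methoxyphenyl)chromane-3,5,7-triol]
Conditions: H2 (1 atm), Pd(OH)2/C, THF/MeOH, rt
Reagents that add atoms: none
Why: Hydrogenolysis removes the four benzyl ethers at this stage, before the reducible cinnamate alkene is introduced, and does not affect C2 or C3.

Step 16
Reactants: 25 4'-O-methylepigallocatechin
Product: 26 (2R,3R)-5,7-bis(tert-butyldimethylsilyloxy)-2-[3,5-bis(tert-butyldimethylsilyloxy)-4-methoxyphenyl]chroman-3-ol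
Conditions: TBSCl (4.4 equiv), imidazole, DMF, 0 °C to rt
Reagents that add atoms: tert-butyldimethylsilyl chloride CC(C)(C)[Si](C)(C)Cl
Why: In this chemoselective silylation the four phenols react much faster than the hindered axial C3 hydroxyl next to the C2 aryl group, so a slight excess over four equivalents of TBSCl should leave the C3 hydroxyl free.

Step 17
Reactants: 27 ferulic acid
Product: 29 (E)-3-[4-(tert-butyldimethylsilyloxy)-3-methoxyphenyl]prop-2-enoic acid, via silyl ester 28 (not isolated)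
Conditions: TBSCl (2.2 equiv), imidazole, DMF, rt; then AcOH/THF/H2O, rt
Reagents that add atoms: tert-butyldimethylsilyl chloride CC(C)(C)[Si](C)(C)Cl
Why: Bis-silylation followed by selective hydrolysis of the far more labile silyl ester should give the phenol-protected acid, since the aryl silyl ether is stable to mild aqueous acid.

Step 18
Reactants: 26 (2R,3R)-5,7-bis(tert-butyldimethylsilyloxy)-2-[3,5-bis(tert-butyldimethylsilyloxy)-4-methoxyphenyl]chroman-3-ol; 29 (E)-3-[4-(tert-butyldimethylsilyloxy)-3-methoxyphenyl]prop-2-enoic acid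
Product: 30 (2R,3R)-5,7-bis(tert-butyldimethylsilyloxy)-2-[3,5-bis(tert-butyldimethylsilyloxy)-4-methoxyphenyl]chroman-3-yl (E)-3-[4-(tert-butyldimethylsilyloxy)-3-methoxyphenyl]prop-2-enoate
Conditions: DCC, DMAP (cat.), CH2Cl2, 0 °C to rt
Reagents that add atoms: none
Why: Steglich esterification (carbodiimide activation, acyl transfer by DMAP) acylates the single free hydroxyl at C3 with retention, since the C3–O bond is not broken.

Step 19
Reactants: 30 penta-silylated ferulate ester
Product: 31 4'-O-methylepigallocatechin-3-O-ferulate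
Conditions: TBAF (6 equiv), AcOH (6 equiv), THF, 0 °C
Reagents that add atoms: none
Why: Fluoride desilylation buffered with acetic acid removes the five aryl silyl ethers without base-induced cleavage or migration of the cinnamate ester and without touching the E alkene, giving the target.

**Compound list**
1 | methyl 3,5-dihydroxy-4-methoxybenzoate | COC(=O)c1cc(O)c(OC)c(O)c1 | starting material
2 | methyl 3,5-bis(benzyloxy)-4-methoxybenzoate | COC(=O)c1cc(OCc2ccccc2)c(OC)c(OCc2ccccc2)c1 | intermediate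
3 | [3,5-bis(benzyloxy)-4-methoxyphenyl]methanol | OCc1cc(OCc2ccccc2)c(OC)c(OCc2ccccc2)c1 | intermediate
4 | 3,5-bis(benzyloxy)-4-methoxybenzaldehyde | O=Cc1cc(OCc2ccccc2)c(OC)c(OCc2ccccc2)c1 | intermediate
5 | racemic 1-[3,5-bis(benzyloxy)-4-methoxyphenyl]prop-2-en-1-ol | C=CC(O)c1cc(OCc2ccccc2)c(OC)c(OCc2ccccc2)c1 | intermediate
6 | (S)-[3,5-bis(benzyloxy)-4-methoxyphenyl][(2R)-oxiran-2-yl]methanol (erythro) | O[C@H]([C@H]1CO1)c1cc(OCc2ccccc2)c(OC)c(OCc2ccccc2)c1 | intermediate
7 | tert-butyl{(S)-[3,5-bis(benzyloxy)-4-methoxyphenyl][(2R)-oxiran-2-yl]methoxy}dimethylsilane | CC(C)(C)[Si](C)(C)O[C@H]([C@H]1CO1)c1cc(OCc2ccccc2)c(OC)c(OCc2ccccc2)c1 | intermediate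
8 | ethynyltrimethylsilane | C#C[Si](C)(C)C | starting material
9 | lithium (trimethylsilyl)acetylide | [Li]C#C[Si](C)(C)C | intermediate
10 | (1S,2R)-1-[3,5-bis(benzyloxy)-4-methoxyphenyl]-1-(tert-butyldimethylsilyloxy)-5-(trimethylsilyl)pent-4-yn-2-ol | C[Si](C)(C)C#CC[C@@H](O)[C@@H](O[Si](C)(C)C(C)(C)C)c1cc(OCc2ccccc2)c(OC)c(OCc2ccccc2)c1 | intermediate
11 | (4R,5S)-4-(benzyloxy)-5-[3,5-bis(benzyloxy)-4-methoxyphenyl]-5-(tert-butyldimethylsilyloxy)-1-(trimethylsilyl)pent-1-yne | C[Si](C)(C)C#CC[C@@H](OCc1ccccc1)[C@@H](O[Si](C)(C)C(C)(C)C)c1cc(OCc2ccccc2)c(OC)c(OCc2ccccc2)c1 | intermediate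
12 | (4R,5S)-4-(benzyloxy)-5-[3,5-bis(benzyloxy)-4-methoxyphenyl]-5-(tert-butyldimethylsilyloxy)pent-1-yne | C#CC[C@@H](OCc1ccccc1)[C@@H](O[Si](C)(C)C(C)(C)C)c1cc(OCc2ccccc2)c(OC)c(OCc2ccccc2)c1 | intermediate
13 | lithium acetylide of 12 | [Li]C#CC[C@@H](OCc1ccccc1)[C@@H](O[Si](C)(C)C(C)(C)C)c1cc(OCc2ccccc2)c(OC)c(OCc2ccccc2)c1 | intermediate
14 | lithium (4R,5S)-4-(benzyloxy)-5-[3,5-bis(benzyloxy)-4-methoxyphenyl]-5-(tert-butyldimethylsilyloxy)pent-1-yn-1-olate (ynolate) | [Li]OC#CC[C@@H](OCc1ccccc1)[C@@H](O[Si](C)(C)C(C)(C)C)c1cc(OCc2ccccc2)c(OC)c(OCc2ccccc2)c1 | intermediate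
15 | (4R,5S)-4-(benzyloxy)-5-[3,5-bis(benzyloxy)-4-methoxyphenyl]-5-(tert-butyldimethylsilyloxy)-1-(triisopropylsilyloxy)pent-1-yne | CC(C)[Si](C(C)C)(C(C)C)OC#CC[C@@H](OCc1ccccc1)[C@@H](O[Si](C)(C)C(C)(C)C)c1cc(OCc2ccccc2)c(OC)c(OCc2ccccc2)c1 | intermediate
16 | 3-ethoxycyclobut-2-en-1-one | CCOC1=CC(=O)C1 | starting material
17 | 3-(benzyloxy)cyclobut-2-en-1-one | O=C1C=C(OCc2ccccc2)C1 | intermediate
18 | 3-(benzyloxy)buta-1,3-dien-1-one (vinylketene) | O=C=CC(=C)OCc1ccccc1 | intermediate
19 | 4-[1-(benzyloxy)ethenyl]-2-{(2R,3S)-2-(benzyloxy)-3-[3,5-bis(benzyloxy)-4-methoxyphenyl]-3-(tert-butyldimethylsilyloxy)propyl}-3-(triisopropylsilyloxy)cyclobut-2-en-1-one (ring C4 unassigned) | O=C1C(C[C@@H](OCc2ccccc2)[C@@H](O[Si](C)(C)C(C)(C)C)c2cc(OCc3ccccc3)c(OC)c(OCc3ccccc3)c2)=C(O[Si](C(C)C)(C(C)C)C(C)C)C1C(=C)OCc1ccccc1 | intermediate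
20 | dienylketene: 5-(benzyloxy)-2-{(2R,3S)-2-(benzyloxy)-3-[3,5-bis(benzyloxy)-4-methoxyphenyl]-3-(tert-butyldimethylsilyloxy)propyl}-3-(triisopropylsilyloxy)hexa-1,3,5-trien-1-one | O=C=C(C[C@@H](OCc1ccccc1)[C@@H](O[Si](C)(C)C(C)(C)C)c1cc(OCc2ccccc2)c(OC)c(OCc2ccccc2)c1)/C(O[Si](C(C)C)(C(C)C)C(C)C)=C\C(=C)OCc1ccccc1 | intermediate
21 | 5-(benzyloxy)-2-{(2R,3S)-2-(benzyloxy)-3-[3,5-bis(benzyloxy)-4-methoxyphenyl]-3-(tert-butyldimethylsilyloxy)propyl}-3-(triisopropylsilyloxy)cyclohexa-2,4-dien-1-one | O=C1CC(OCc2ccccc2)=CC(O[Si](C(C)C)(C(C)C)C(C)C)=C1C[C@@H](OCc1ccccc1)[C@@H](O[Si](C)(C)C(C)(C)C)c1cc(OCc2ccccc2)c(OC)c(OCc2ccccc2)c1 | intermediate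
22 | 5-(benzyloxy)-2-{(2R,3S)-2-(benzyloxy)-3-[3,5-bis(benzyloxy)-4-methoxyphenyl]-3-(tert-butyldimethylsilyloxy)propyl}-3-(triisopropylsilyloxy)phenol | Oc1cc(OCc2ccccc2)cc(O[Si](C(C)C)(C(C)C)C(C)C)c1C[C@@H](OCc1ccccc1)[C@@H](O[Si](C)(C)C(C)(C)C)c1cc(OCc2ccccc2)c(OC)c(OCc2ccccc2)c1 | intermediate
23 | 5-(benzyloxy)-2-{(2R,3S)-2-(benzyloxy)-3-[3,5-bis(benzyloxy)-4-methoxyphenyl]-3-hydroxypropyl}benzene-1,3-diol | Oc1cc(OCc2ccccc2)cc(O)c1C[C@@H](OCc1ccccc1)[C@@H](O)c1cc(OCc2ccccc2)c(OC)c(OCc2ccccc2)c1 | intermediate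
24 | (2R,3R)-3,7-bis(benzyloxy)-2-[3,5-bis(benzyloxy)-4-methoxyphenyl]chroman-5-ol | c1ccccc1CO[C@@H]2Cc3c(O)cc(OCc4ccccc4)cc3O[C@@H]2c2cc(OCc3ccccc3)c(OC)c(OCc3ccccc3)c2 | intermediate
25 | 4'-O-methylepigallocatechin, (2R,3R)-2-(3,5-dihydroxy-4-methoxyphenyl)chromane-3,5,7-triol | O[C@@H]1Cc2c(O)cc(O)cc2O[C@@H]1c1cc(O)c(OC)c(O)c1 | intermediate
26 | (2R,3R)-5,7-bis(tert-butyldimethylsilyloxy)-2-[3,5-bis(tert-butyldimethylsilyloxy)-4-methoxyphenyl]chroman-3-ol | O[C@@H]1Cc2c(O[Si](C)(C)C(C)(C)C)cc(O[Si](C)(C)C(C)(C)C)cc2O[C@@H]1c1cc(O[Si](C)(C)C(C)(C)C)c(OC)c(O[Si](C)(C)C(C)(C)C)c1 | intermediate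
27 | ferulic acid, (E)-3-(4-hydroxy-3-methoxyphenyl)prop-2-enoic acid | COc1cc(/C=C/C(=O)O)ccc1O | starting material
28 | tert-butyldimethylsilyl (E)-3-[4-(tert-butyldimethylsilyloxy)-3-methoxyphenyl]prop-2-enoate | COc1cc(/C=C/C(=O)O[Si](C)(C)C(C)(C)C)ccc1O[Si](C)(C)C(C)(C)C | intermediate
29 | (E)-3-[4-(tert-butyldimethylsilyloxy)-3-methoxyphenyl]prop-2-enoic acid | COc1cc(/C=C/C(=O)O)ccc1O[Si](C)(C)C(C)(C)C | intermediate
30 | (2R,3R)-5,7-bis(tert-butyldimethylsilyloxy)-2-[3,5-bis(tert-butyldimethylsilyloxy)-4-methoxyphenyl]chroman-3-yl (E)-3-[4-(tert-butyldimethylsilyloxy)-3-methoxyphenyl]prop-2-enoate | COc1cc(/C=C/C(=O)O[C@@H]2Cc3c(O[Si](C)(C)C(C)(C)C)cc(O[Si](C)(C)C(C)(C)C)cc3O[C@@H]2c2cc(O[Si](C)(C)C(C)(C)C)c(OC)c(O[Si](C)(C)C(C)(C)C)c2)ccc1O[Si](C)(C)C(C)(C)C | intermediate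
31 | 4'-O-methylepigallocatechin-3-O-ferulate | COc1cc(/C=C/C(=O)O[C@@H]2Cc3c(O)cc(O)cc3O[C@@H]2c2cc(O)c(OC)c(O)c2)ccc1O | target

**Step count**
Total: 19 steps. Longest linear sequence: 17 steps (steps 1–10, 12–16, 18 and 19); steps 11 and 17 are side branches.

**Steps most likely to fail**

1. Step 12 (benzannulation). The donor-stabilised cyclobutenone 17 may open to its vinylketene only slowly. At the temperature then required, thermal 1,3-silyl shift of the siloxyalkyne to a silylketene, or acylation of the newly formed phenol by vinylketene, could outrun the cycloaddition. Fallback, from 7 back to 25, with ring A taken from phloroglucinol instead of being built. Phloroglucinol is converted with MOMCl and i-Pr2NEt into 1,3,5-tris(methoxymethoxy)benzene F1. F1 is lithiated between two acetal oxygens (n-BuLi, THF, 0 °C) and opens the silylated epoxide 7 at its CH2 terminus (BF3·OEt2, −78 °C) to (1S,2R)-1-[3,5-bis(benzyloxy)-4-methoxyphenyl]-1-(tert-butyldimethylsilyloxy)-3-[2,4,6-tris(methoxymethoxy)phenyl]propan-2-ol F2. Benzylation under the conditions of step 8 gives the benzyl ether F3. HCl in MeOH (0 °C to rt) removes the three MOM groups and the TBS ether to give the tetraol 2-{(2R,3S)-2-(benzyloxy)-3-[3,5-bis(benzyloxy)-4-methoxyphenyl]-3-hydroxypropyl}benzene-1,3,5-triol F4. Mitsunobu closure as in step 14 gives (2R,3R)-3-(benzyloxy)-2-[3,5-bis(benzyloxy)-4-methoxyphenyl]chromane-5,7-diol F5, and hydrogenolysis as in step 15 returns to 25.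

2. Step 14 (Mitsunobu closure). The hindered benzylic carbinol may be activated poorly, or the oxyphosphonium ion may ionise or eliminate toward the enol ether instead of undergoing clean SN2 closure, eroding the C2 configuration. Fallback, from 22 back to 24, with stepwise sulfonate activation and fluoride-triggered displacement. The free phenol of 22 is silylated (TBSCl, imidazole, DMF) to the bis(aryl silyl ether) F6. The alkyl TBS ether alone is cleaved with CSA in MeOH/CH2Cl2, which aryl silyl ethers resist, to give the benzylic alcohol F7. Ms2O and Et3N in CH2Cl2 at −40 °C (no chloride present) give the mesylate F8. TBAF in THF at 0 °C then cleaves both aryl silyl ethers, and the phenoxide set free displaces the mesylate with inversion to give 24.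

3. Step 11 (enol ether exchange). Benzyl alcohol may attack the strained ring at the carbonyl carbon and open it to an acetoacetate-type ester instead of exchanging at C3. Fallback, from 16 back to 17 in two steps. Cold dilute aqueous HCl hydrolyses 16 to cyclobutane-1,3-dione F9, and its acidic enol is then O-benzylated under Mitsunobu conditions (BnOH, PPh3, DIAD, THF, 0 °C) to give 17.

**Further compounds**
F1 | step 12 | 1,3,5-tris(methoxymethoxy)benzene | COCOc1cc(OCOC)cc(OCOC)c1
F2 | step 12 | (1S,2R)-1-[3,5-bis(benzyloxy)-4-methoxyphenyl]-1-(tert-butyldimethylsilyloxy)-3-[2,4,6-tris(methoxymethoxy)phenyl]propan-2-ol | COCOc1cc(OCOC)cc(OCOC)c1C[C@@H](O)[C@@H](O[Si](C)(C)C(C)(C)C)c1cc(OCc2ccccc2)c(OC)c(OCc2ccccc2)c1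
F3 | step 12 | benzyl ether of F2, tert-butyl{(1S,2R)-2-(benzyloxy)-1-[3,5-bis(benzyloxy)-4-methoxyphenyl]-3-[2,4,6-tris(methoxymethoxy)phenyl]propoxy}dimethylsilane | COCOc1cc(OCOC)cc(OCOC)c1C[C@@H](OCc1ccccc1)[C@@H](O[Si](C)(C)C(C)(C)C)c1cc(OCc2ccccc2)c(OC)c(OCc2ccccc2)c1
F4 | step 12 | 2-{(2R,3S)-2-(benzyloxy)-3-[3,5-bis(benzyloxy)-4-methoxyphenyl]-3-hydroxypropyl}benzene-1,3,5-triol | Oc1cc(O)cc(O)c1C[C@@H](OCc1ccccc1)[C@@H](O)c1cc(OCc2ccccc2)c(OC)c(OCc2ccccc2)c1
F5 | step 12 | (2R,3R)-3-(benzyloxy)-2-[3,5-bis(benzyloxy)-4-methoxyphenyl]chromane-5,7-diol | c1ccccc1CO[C@@H]2Cc3c(O)cc(O)cc3O[C@@H]2c2cc(OCc3ccccc3)c(OC)c(OCc3ccccc3)c2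
F6 | step 14 | O-TBS ether of 22, with aryl OTBS, aryl OTIPS and alkyl OTBS | CC(C)(C)[Si](C)(C)Oc1cc(OCc2ccccc2)cc(O[Si](C(C)C)(C(C)C)C(C)C)c1C[C@@H](OCc1ccccc1)[C@@H](O[Si](C)(C)C(C)(C)C)c1cc(OCc2ccccc2)c(OC)c(OCc2ccccc2)c1
F7 | step 14 | (1S,2R)-2-(benzyloxy)-1-[3,5-bis(benzyloxy)-4-methoxyphenyl]-3-[4-(benzyloxy)-2-(tert-butyldimethylsilyloxy)-6-(triisopropylsilyloxy)phenyl]propan-1-ol | CC(C)(C)[Si](C)(C)Oc1cc(OCc2ccccc2)cc(O[Si](C(C)C)(C(C)C)C(C)C)c1C[C@@H](OCc1ccccc1)[C@@H](O)c1cc(OCc2ccccc2)c(OC)c(OCc2ccccc2)c1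
F8 | step 14 | methanesulfonate of F7 | CC(C)(C)[Si](C)(C)Oc1cc(OCc2ccccc2)cc(O[Si](C(C)C)(C(C)C)C(C)C)c1C[C@@H](OCc1ccccc1)[C@@H](OS(C)(=O)=O)c1cc(OCc2ccccc2)c(OC)c(OCc2ccccc2)c1
F9 | step 11 | cyclobutane-1,3-dione | O=C1CC(=O)C1
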